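The tetrahydrofuran ring is cut at C2–C3 and C4–C5. Because O1 is flanked by two bare methylene groups (C2 and C5), that three-atom unit can be delivered as the simplest carbonyl ylide, while the trans-disposed benzylic arms on C3 and C4 trace back to an E-configured double bond. One [3+2] cycloaddition should therefore close the ring, make both C–C bonds and set both stereocentres. The alkene partner is the twofold-symmetric (E)-1,4-bis(3,4-dimethoxyphenyl)but-2-ene-1,4-dione. Its aroyl groups activate the double bond, bind a chiral Lewis acid and already hold every remaining carbon of the target; they are deoxygenated to the benzyl groups afterwards.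

Key step: step 3

Assumption: the sense of induction for an aroyl ketone bound through one oxygen cannot be predicted with confidence, so the route is written for whichever antipode of iPr-pybox (2,6-bis(4-isopropyl-4,5-dihydro-1,3-oxazol-2-yl)pyridine) delivers the (3R,4R) adduct; the two are equally available, and the first run shows which is needed.

Step 1
Reactants: 1 veratrole (1,2-dimethoxybenzene); 2 fumaryl chloride ((E)-but-2-enedioyl dichloride)
Product: 3 (E)-1,4-bis(3,4-dimethoxyphenyl)but-2-ene-1,4-dione
Conditions: 1 (2.2 equiv), AlCl3 (2.5 equiv), CH2Cl2, 0 °C to rt; ice/aq. HCl quench; recrystallisation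
Reagents that add atoms: none
Why: Twofold Friedel–Crafts acylation, in which each acyl end of 2 attacks a veratrole ring para to a methoxy group (the only activated, unhindered position), the new ketone deactivates its own ring against a second acylation, and the thermodynamically preferred E geometry of the fumaroyl unit is kept.

Step 2
Reactants: 4 (trimethylsilyl)methanol
Product: 5 chloromethyl (trimethylsilyl)methyl ether, Me3SiCH2–O–CH2Cl
Conditions: (CH2O)n (1.1 equiv), dry HCl gas, neat, 0 °C; separate the aqueous layer, dry over CaCl2, distil under reduced pressure; use fresh
Reagents that add atoms: paraformaldehyde (as formaldehyde), C=O; hydrogen chloride, Cl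
Why: Classical chloromethyl ether synthesis (chloromethylation of an alcohol), in which the hemiformal of 4 is converted by HCl through the oxocarbenium ion into the α-chloro ether, while the C–Si bond is inert to anhydrous HCl at 0 °C.

Step 3
Reactants: 3 (E)-1,4-bis(3,4-dimethoxyphenyl)but-2-ene-1,4-dione; 5 chloromethyl (trimethylsilyl)methyl ether
Product: 7 (3R,4R)-3,4-bis(3,4-dimethoxybenzoyl)tetrahydrofuran (trans), via formaldehyde O-methylide 6 (not isolated)
Conditions: Sc(OTf)3 (20 mol %), iPr-pybox (24 mol %, enantiomer selected to give 7), 3, CH2Cl2–MeCN, 0 °C; then solid CsF (3 equiv) and 5 (2 equiv, added over 6 h), 0 °C to rt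
Reagents that add atoms: none
Why: Proposed new method: fluoride attacks silicon of 5 as chloride leaves (1,3-elimination, giving Me3SiF and CsCl), and the nucleophilic ylide 6 so released adds across the C=C bond of 3 while 3 is held through one aroyl oxygen on the Sc(OTf)3–pybox complex (trivalent scandium), which lowers the alkene LUMO. The closest known reaction types are the racemic fluoride-triggered [3+2] cycloaddition of this same ylide with electron-poor alkenes and the chiral-Lewis-acid-catalysed cycloadditions of diazo-derived carbonyl ylides with two-point-binding N-acyl oxazolidinone dipolarophiles; what is new is their combination on a singly bound enedione in the presence of fluoride. The tetrahydrofuran ring closes by an intermolecular suprafacial [3+2] cycloaddition that forms C2–C3 and C4–C5 together, and if bond formation were asynchronous the enolate carbon should collapse onto the oxocarbenium carbon (5-endo) faster than the C3–C4 bond can rotate. C3 and C4 are set relative to each other by the E geometry of 3, which a suprafacial addition translates into trans, and in the absolute sense by the pybox ligand, which leaves one of the two enantiotopic alkene faces open; the twofold axis of 3 makes both carbonyl groups equivalent binding sites and, both partners being symmetric, there is no regiochemistry to control. The step needs enantioface selectivity and C=C over C=O selectivity: pre-complexation, a fluoride source that stays largely undissolved and slow addition of 5 are meant to keep free fluoride and the unselective reaction of uncomplexed 3 to a minimum, and the doubly activated alkene is a much better dipolarophile than the hindered aryl ketone carbonyls conjugated to donor rings.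

Step 4
Reactants: 7 (3R,4R)-3,4-bis(3,4-dimethoxybenzoyl)tetrahydrofuran
Product: 8 (3R,4R)-3,4-bis[(3,4-dimethoxyphenyl)(hydroxy)methyl]tetrahydrofuran, mixture of epimers at the two carbinol carbons
Conditions: NaBH4 (3 equiv), CeCl3·7H2O (2 equiv), MeOH–CH2Cl2, −20 to 0 °C; aq. NH4Cl
Reagents that add atoms: none
Why: Luche-type borohydride reduction of two aryl ketones under cold, nearly neutral conditions, which should leave the enolisable centres C3 and C4 untouched; the two new carbinol centres form without control and are removed in step 6.

Step 5
Reactants: 8 diol, mixture of carbinol epimers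
Product: 9 (3R,4R)-3,4-bis[acetoxy(3,4-dimethoxyphenyl)methyl]tetrahydrofuran, mixture of epimers at the two acetoxy-bearing carbons
Conditions: Ac2O (4 equiv), pyridine, DMAP (10 mol %), CH2Cl2, 0 °C to rt
Reagents that add atoms: acetic anhydride, CC(=O)OC(C)=O
Why: DMAP-catalysed acyl transfer to secondary benzylic alcohols under basic conditions that cannot ionise the electron-rich benzylic C–O bonds, so neither cyclic ether formation nor Friedel–Crafts ring closure onto the other aryl ring can start.

Step 6
Reactants: 9 diacetate, mixture of epimers
Product: 10 (3R,4R)-3,4-bis(3,4-dimethoxybenzyl)tetrahydrofuran (trans), the target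
Conditions: H2 (3 bar), 10 % Pd/C, EtOAc–EtOH, rt
Reagents that add atoms: none
Why: Palladium-catalysed hydrogenolysis of benzylic C–O bonds, eased by the acetate leaving groups and the electron-rich rings; the ring C–O bonds are not benzylic and C3 and C4 take no part, so all epimers of 9 should converge on the single (3R,4R) product.

Compound list
1 | veratrole (1,2-dimethoxybenzene) | COc1ccccc1OC | starting material
2 | fumaryl chloride ((E)-but-2-enedioyl dichloride) | O=C(Cl)/C=C/C(=O)Cl | starting material
3 | (E)-1,4-bis(3,4-dimethoxyphenyl)but-2-ene-1,4-dione | COc1ccc(C(=O)/C=C/C(=O)c2ccc(OC)c(OC)c2)cc1OC | intermediate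
4 | (trimethylsilyl)methanol | C[Si](C)(C)CO | starting material
5 | chloromethyl (trimethylsilyl)methyl ether | C[Si](C)(C)COCCl | intermediate
6 | formaldehyde O-methylide (parent carbonyl ylide; formed in the flask, not isolated) | [CH2-][O+]=C | intermediate
7 | (3R,4R)-3,4-bis(3,4-dimethoxybenzoyl)tetrahydrofuran | COc1ccc(C(=O)[C@H]2COC[C@@H]2C(=O)c2ccc(OC)c(OC)c2)cc1OC | intermediate
8 | (3R,4R)-3,4-bis[(3,4-dimethoxyphenyl)(hydroxy)methyl]tetrahydrofuran (carbinol centres unassigned, mixture) | COc1ccc(C(O)[C@H]2COC[C@@H]2C(O)c2ccc(OC)c(OC)c2)cc1OC | intermediate
9 | (3R,4R)-3,4-bis[acetoxy(3,4-dimethoxyphenyl)methyl]tetrahydrofuran (acetoxy-bearing centres unassigned, mixture) | COc1ccc(C(OC(C)=O)[C@H]2COC[C@@H]2C(OC(C)=O)c2ccc(OC)c(OC)c2)cc1OC | intermediate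
10 | (3R,4R)-3,4-bis(3,4-dimethoxybenzyl)tetrahydrofuran | COc1ccc(C[C@H]2COC[C@@H]2Cc2ccc(OC)c(OC)c2)cc1OC | target

Total step count: 6.
Longest linear sequence: 5 steps (steps 1, 3, 4, 5 and 6); step 2 is a one-step branch.

Steps most likely to fail

Step 3. Fluoride may be captured by the scandium centre, which switches the chiral complex off; the ylide then reacts with uncomplexed 3 without facial control and the enantioselectivity collapses. A second failure mode is addition of the ylide to a Lewis-acid-bound C=O group instead of the alkene. The fallback uses known chemistry and sets out from 3 and 5. The cycloaddition is run without any Lewis acid (CsF, MeCN, rt), the established racemic mode of this ylide with electron-poor alkenes, and should give racemic trans-3,4-bis(3,4-dimethoxybenzoyl)tetrahydrofuran F1. The enantiomers are then separated by preparative chromatography on a chiral stationary phase (amylose tris(3,5-dimethylphenylcarbamate), supercritical CO2/MeOH), and the (3R,4R) enantiomer comes back to the route as 7.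

Step 6. Cleavage of the hindered secondary benzylic C–O bonds may be slow or stop halfway. Acetic acid may also be lost towards a styrene, which would erase C3 or C4 before the double bond is hydrogenated again. The fallback sets out from diol 8 and replaces the metal-surface hydrogenolysis by a radical chain deoxygenation (Barton–McCombie). NaH, CS2 and MeI in THF should give the bis(S-methyl xanthate) of 8, (3R,4R)-3,4-bis{(3,4-dimethoxyphenyl)[(methylsulfanyl)carbonothioyloxy]methyl}tetrahydrofuran F2. Bu3SnH with Et3B/air in toluene at rt then exchanges both C–O bonds for C–H through benzylic radicals that leave C3 and C4 alone, and the sequence comes back to the route at target 10.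

Step 1. AlCl3 may cleave a methoxy group para to the new ketone, HCl or a second arene may add across the activated double bond, or the reaction may stall after one acylation. The fallback avoids the Lewis acid and sets out from 2 and 1. Fumaryl chloride 2 with N,O-dimethylhydroxylamine hydrochloride and pyridine in CH2Cl2 should give the bis-Weinreb amide (E)-N1,N4-dimethoxy-N1,N4-dimethylbut-2-enediamide F3. Veratrole 1 is brominated (NBS, MeCN) to 4-bromo-1,2-dimethoxybenzene F4, which with Mg in THF gives (3,4-dimethoxyphenyl)magnesium bromide F5. Addition of F5 (2.2 equiv) to F3 at −40 to 0 °C, followed by an inverse quench into cold 1 M HCl, should release the enedione (Weinreb ketone synthesis; the chelated tetrahedral intermediates prevent over-addition, and the acidic quench keeps the liberated amine from adding to the enedione). The sequence comes back to the route at 3.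

Further compounds
F1 | step 3 | racemic trans-3,4-bis(3,4-dimethoxybenzoyl)tetrahydrofuran (1:1 mixture of the 3R,4R and 3S,4S enantiomers) | COc1ccc(C(=O)[C@H]2COC[C@@H]2C(=O)c2ccc(OC)c(OC)c2)cc1OC.COc1ccc(C(=O)[C@@H]2COC[C@H]2C(=O)c2ccc(OC)c(OC)c2)cc1OC
F2 | step 6 | (3R,4R)-3,4-bis{(3,4-dimethoxyphenyl)[(methylsulfanyl)carbonothioyloxy]methyl}tetrahydrofuran (bis-xanthate of 8, carbinol centres unassigned) | COc1ccc(C(OC(=S)SC)[C@H]2COC[C@@H]2C(OC(=S)SC)c2ccc(OC)c(OC)c2)cc1OC
F3 | step 1 | (E)-N1,N4-dimethoxy-N1,N4-dimethylbut-2-enediamide | CON(C)C(=O)/C=C/C(=O)N(C)OC
F4 | step 1 | 4-bromo-1,2-dimethoxybenzene | COc1ccc(Br)cc1OC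
F5 | step 1 | (3,4-dimethoxyphenyl)magnesium bromide | COc1ccc([Mg]Br)cc1OC
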